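**Retrosynthetic overview**

- The target is taken back by O8-methylation and para-hydroxylation at C8 to 5-hydroxy-7,2',5'-trimethoxyflavone, so that the one oxygen outside the acetate pattern is added last.
- The strategy rests on ring A of that flavone: oxygen sits on the alternate carbons C5, C7 and C8a, and C4a carries the C4(=O)–C3–C2–aryl chain, which is the pattern of an arylpropynoyl starter extended by three acetate units.
- Bonds C4a–C8a (ring A) and O1–C2 (ring C) are therefore cut together, giving an isomeric 4-methoxy-2-pyranone with a CH2–CO–C≡C–aryl side chain at C6, a lactone-masked tetraketide.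
- This pyranone ynone is cut at C4–C4a into lithiated 4-methoxy-6-methyl-2-pyranone and an arylpropynoic Weinreb amide, the latter made from 2,5-dimethoxybenzaldehyde by Corey–Fuchs homologation.
- Ring order: ring B and the sacrificial pyranone are bought; ring A forms first and ring C second, both in the key step.

Key step: step 4

Remark: 4-methoxy-6-methyl-2H-pyran-2-one is assumed to be purchased (it is otherwise one O-methylation from 4-hydroxy-6-methyl-2-pyranone); flavone locants are used for the pyranone precursor, so that pyranone C2, C3, C4, C5, C6 are C8a, C8, C7, C6, C5, the side-chain CH2 is C4a, the ketone is C4 and the alkyne carbons are C3 and C2.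

**Route**

Step 1
Reactants: 1 2,5-dimethoxybenzaldehyde
Product: 2 2-(2,2-dibromoethenyl)-1,4-dimethoxybenzene
Conditions: CBr4 (2 equiv), PPh3 (4 equiv), CH2Cl2, 0 °C
Reagents that add atoms: carbon tetrabromide, BrC(Br)(Br)Br
Why: Corey–Fuchs dibromo-olefination, in which Ph3P=CBr2 formed in the flask from PPh3 and CBr4 should convert the unhindered aryl aldehyde into the 1,1-dibromoalkene by a Wittig reaction that leaves the aryl methyl ethers untouched.

Step 2
Reactants: 2 2-(2,2-dibromoethenyl)-1,4-dimethoxybenzene, 3 N-methoxy-N-methylcarbamoyl chloride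
Product: 5 3-(2,5-dimethoxyphenyl)-N-methoxy-N-methylprop-2-ynamide, via lithium arylacetylide 4 (not isolated)
Conditions: n-BuLi (2.1 equiv), THF, −78 °C; then 3 (1.2 equiv), −78 °C to 0 °C
Reagents that add atoms: none
Why: Second stage of the Corey–Fuchs homologation, in which n-BuLi effects dehydrobromination and bromine–lithium exchange to the lithium acetylide, which is then acylated at carbon by the carbamoyl chloride (addition–elimination), a standard entry to alkynyl Weinreb amides; ortho-lithiation of the dimethoxyarene should not compete at −78 °C.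

Step 3
Reactants: 6 4-methoxy-6-methyl-2H-pyran-2-one, 5 3-(2,5-dimethoxyphenyl)-N-methoxy-N-methylprop-2-ynamide
Product: 9 6-[4-(2,5-dimethoxyphenyl)-2-oxobut-3-yn-1-yl]-4-methoxy-2H-pyran-2-one, via lithiated pyranone 7 (not isolated), via tetrahedral lithium adduct 8 (not isolated)
Conditions: LiN(i-Pr)2 (LDA, 1.1 equiv), THF, −78 °C; then 5, −78 °C; inverse quench into cold 1 M HCl
Reagents that add atoms: none
Why: Acylation of a lithium dienolate by a Weinreb amide, in which the base removes a proton from the vinylogous C6-methyl group, the hard dienolate adds 1,2 to the amide carbonyl, and the chelated tetrahedral adduct persists until the acid quench, so that the acidic β-keto product never meets the base and the liberated amine is protonated before it can add to the ynone.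

Step 4
Reactants: 9 6-[4-(2,5-dimethoxyphenyl)-2-oxobut-3-yn-1-yl]-4-methoxy-2H-pyran-2-one
Product: 12 5-hydroxy-7,2',5'-trimethoxyflavone, via ring-opened keto ester 10 (not isolated), via dihydroxyaryl ynone 11 (not isolated)
Conditions: Mg(OMe)2 (3 equiv), MeOH, reflux; then 2 M HCl, 50 °C
Reagents that add atoms: none
Why: Proposed new method: Mg(OMe)2 should first turn the acidic C4a methylene of 9 into its magnesium enolate, and methoxide should then open the lactone reversibly at C8a to the chelated keto ester 10, in which the former ring oxygen is the C5 carbonyl, C8a is a methyl ester and C7 remains a methyl enol ether; the magnesium-bound C4a carbon attacks C8a, methoxide is expelled, the ring enolizes to the aromatic ynone 11, and one of its phenoxides adds to alkyne carbon C2 to form O1–C2. The closest known reaction type is the Mg(OMe)2-mediated Claisen cyclization of 3,5,7-triketo esters and of their 2-pyranone forms to acylphloroglucinols, followed by the familiar cyclization of 2-hydroxyaryl ynones to flavones; the alkynyl ketone terminus in the folding step is the part that has not been shown. Ring A closes by a 6-exo-trig Claisen (Dieckmann-type) condensation, and ring C by a 6-endo-dig oxa-Michael addition or, where methanol has added to the ynone first, by addition–elimination on the β-methoxy enone, which the warm acid finish completes. No stereocenter is formed. The step needs Claisen folding (C4a to C8a) to win over aldol folding (C8 to C4) and over O-attack on the alkyne, which is secured because C8 is a vinylic enol-ether carbon that cannot become an enolate, magnesium ties the C4–C5 diketonate oxygens into a chelate with C4a as the nucleophile, and O-attack on the ester only re-forms 9; it also needs 6-endo over 5-exo closure, which is helped by the two phenols of 11 being equivalent and by the acid finish through the β-methoxy enone, which leads to the 4-pyranone.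

Step 5
Reactants: 12 5-hydroxy-7,2',5'-trimethoxyflavone
Product: 14 5,8-dihydroxy-7,2',5'-trimethoxyflavone, via potassium 8-sulfate 13 (not isolated)
Conditions: K2S2O8 (1.2 equiv), aq. KOH, pyridine, 15–20 °C; then conc. HCl, 90 °C, N2
Reagents that add atoms: potassium peroxydisulfate, [K+].[K+].[O-]S(=O)(=O)OOS(=O)(=O)[O-]
Why: Elbs persulfate oxidation, in which the phenoxide of the 5-hydroxyl attacks a peroxide oxygen of peroxydisulfate through its para carbon C8 to give the aryl sulfate that hot acid hydrolyzes to the 5,8-hydroquinone, a transformation long used on 5-hydroxyflavones; ring B has no phenoxide and should not be attacked.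

Step 6
Reactants: 14 5,8-dihydroxy-7,2',5'-trimethoxyflavone
Product: 15 5-hydroxy-7,8,2',5'-tetramethoxyflavone
Conditions: Me2SO4 (1.05 equiv), K2CO3, acetone, reflux, N2
Reagents that add atoms: dimethyl sulfate, COS(=O)(=O)OC
Why: Selective Williamson methylation, since the 8-hydroxyl is a free phenol that K2CO3 deprotonates whereas the 5-hydroxyl is held in a hydrogen bond to the C4 carbonyl and is far less nucleophilic, so one equivalent of dimethyl sulfate should methylate O8 only.

**Compound list**

1 | 2,5-dimethoxybenzaldehyde | COc1ccc(OC)c(C=O)c1 | starting material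
2 | 2-(2,2-dibromoethenyl)-1,4-dimethoxybenzene | COc1ccc(OC)c(C=C(Br)Br)c1 | intermediate
3 | N-methoxy-N-methylcarbamoyl chloride | CON(C)C(=O)Cl | starting material
4 | lithium (2,5-dimethoxyphenyl)acetylide | [Li]C#Cc1cc(OC)ccc1OC | intermediate
5 | 3-(2,5-dimethoxyphenyl)-N-methoxy-N-methylprop-2-ynamide | CON(C)C(=O)C#Cc1cc(OC)ccc1OC | intermediate
6 | 4-methoxy-6-methyl-2H-pyran-2-one | COc1cc(C)oc(=O)c1 | starting material
7 | 6-(lithiomethyl)-4-methoxy-2H-pyran-2-one (lithium dienolate) | [Li]Cc1cc(OC)cc(=O)o1 | intermediate
8 | lithium 4-(2,5-dimethoxyphenyl)-2-[methoxy(methyl)amino]-1-(4-methoxy-2-oxo-2H-pyran-6-yl)but-3-yn-2-olate (racemic) | COc1cc(CC(O[Li])(C#Cc2cc(OC)ccc2OC)N(C)OC)oc(=O)c1 | intermediate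
9 | 6-[4-(2,5-dimethoxyphenyl)-2-oxobut-3-yn-1-yl]-4-methoxy-2H-pyran-2-one | COc1cc(CC(=O)C#Cc2cc(OC)ccc2OC)oc(=O)c1 | intermediate
10 | methyl (2E)-9-(2,5-dimethoxyphenyl)-3-methoxy-5,7-dioxonon-2-en-8-ynoate (as its magnesium chelate) | COC(=O)/C=C(/OC)CC(=O)CC(=O)C#Cc1cc(OC)ccc1OC | intermediate
11 | 1-(2,6-dihydroxy-4-methoxyphenyl)-3-(2,5-dimethoxyphenyl)prop-2-yn-1-one | COc1cc(O)c(C(=O)C#Cc2cc(OC)ccc2OC)c(O)c1 | intermediate
12 | 5-hydroxy-7,2',5'-trimethoxyflavone | COc1ccc(OC)c(-c2cc(=O)c3c(O)cc(OC)cc3o2)c1 | intermediate
13 | potassium 2-(2,5-dimethoxyphenyl)-5-hydroxy-7-methoxy-4-oxo-4H-chromen-8-yl sulfate | COc1ccc(OC)c(-c2cc(=O)c3c(O)cc(OC)c(OS(=O)(=O)[O-])c3o2)c1.[K+] | intermediate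
14 | 5,8-dihydroxy-7,2',5'-trimethoxyflavone | COc1ccc(OC)c(-c2cc(=O)c3c(O)cc(OC)c(O)c3o2)c1 | intermediate
15 | 5-hydroxy-7,8,2',5'-tetramethoxyflavone | COc1ccc(OC)c(-c2cc(=O)c3c(O)cc(OC)c(OC)c3o2)c1 | target

**Summary**

Total step count: 6. Longest linear sequence: 6 steps (1 → 2 → 5 → 9 → 12 → 14 → 15); 3 and 6 enter as purchased compounds.

**Steps most likely to fail**

Step 4 (proposed new method). Several processes could divert the cascade:
- conjugate addition of a diketonate oxygen to the alkynyl ketone ahead of the Claisen closure, closing a 4-pyranone on the wrong oxygen;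
- methoxide attack at C4 with loss of the arylacetylide;
- 5-exo closure of the phenoxide to an aurone;
- aldol-type folding.

The fallback uses known chemistry, sets out from 1 and returns at 12. Claisen–Schmidt condensation of 1 with purchased 1-(2-hydroxy-4,6-dimethoxyphenyl)ethanone (KOH, EtOH, room temperature) should give (E)-3-(2,5-dimethoxyphenyl)-1-(2-hydroxy-4,6-dimethoxyphenyl)prop-2-en-1-one F1. Oxidative cyclization with catalytic I2 in DMSO at 130 °C should give 5,7,2',5'-tetramethoxyflavone F2. BCl3 in CH2Cl2 at 0 °C should then cleave only the 5-O-methyl group peri to the carbonyl, by chelation, to give 12.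

Step 5. The chelated phenoxide is a weak nucleophile toward peroxydisulfate, so conversion may stall. Radical over-oxidation of the hydroquinone and alkaline opening of ring C may also erode the material.

The fallback replaces oxidative hydroxylation by halogenation and copper-mediated etherification; it sets out from 12 and returns at 15. Benzylation of the chelated hydroxyl (BnBr, K2CO3, DMF, 80 °C) should give 5-benzyloxy-7,2',5'-trimethoxyflavone F3. Iodination (N-iodosuccinimide, catalytic CF3CO2H, MeCN) is expected at C8, as is usual for 5,7-dialkoxyflavones, to give 5-benzyloxy-8-iodo-7,2',5'-trimethoxyflavone F4. Ullmann-type methoxylation (NaOMe, CuBr, DMF–MeOH, 110 °C) should give 5-benzyloxy-7,8,2',5'-tetramethoxyflavone F5. Hydrogenolysis (H2, Pd/C, EtOAc) should then free the 5-hydroxyl and give 15.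

Step 3. The dienolate may add in conjugate fashion to the ynamide, or proton transfer and competing ring lithiation may leave the amide unconsumed.

The fallback replaces acylation by aldehyde addition and oxidation; it sets out from 2 and 6 and returns at 9. Compound 2 is treated with n-BuLi (2.1 equiv, THF, −78 °C) and the acetylide is quenched with DMF to give 3-(2,5-dimethoxyphenyl)prop-2-ynal F6. The lithiated pyranone 7, made from 6 as in step 3, should add 1,2 to this aldehyde at −78 °C to give racemic 6-[4-(2,5-dimethoxyphenyl)-2-hydroxybut-3-yn-1-yl]-4-methoxy-2H-pyran-2-one F7. Oxidation of the propargylic alcohol with Dess–Martin periodinane (NaHCO3, CH2Cl2, 0 °C) should give 9.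

**Further compounds**

F1 | step 4 | (E)-3-(2,5-dimethoxyphenyl)-1-(2-hydroxy-4,6-dimethoxyphenyl)prop-2-en-1-one | COc1cc(O)c(C(=O)/C=C/c2cc(OC)ccc2OC)c(OC)c1
F2 | step 4 | 5,7,2',5'-tetramethoxyflavone | COc1ccc(OC)c(-c2cc(=O)c3c(OC)cc(OC)cc3o2)c1
F3 | step 5 | 5-benzyloxy-7,2',5'-trimethoxyflavone | COc1ccc(OC)c(-c2cc(=O)c3c(OCc4ccccc4)cc(OC)cc3o2)c1
F4 | step 5 | 5-benzyloxy-8-iodo-7,2',5'-trimethoxyflavone | COc1ccc(OC)c(-c2cc(=O)c3c(OCc4ccccc4)cc(OC)c(I)c3o2)c1
F5 | step 5 | 5-benzyloxy-7,8,2',5'-tetramethoxyflavone | COc1ccc(OC)c(-c2cc(=O)c3c(OCc4ccccc4)cc(OC)c(OC)c3o2)c1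
F6 | step 3 | 3-(2,5-dimethoxyphenyl)prop-2-ynal | COc1ccc(OC)c(C#CC=O)c1
F7 | step 3 | racemic 6-[4-(2,5-dimethoxyphenyl)-2-hydroxybut-3-yn-1-yl]-4-methoxy-2H-pyran-2-one | COc1cc(CC(O)C#Cc2cc(OC)ccc2OC)oc(=O)c1
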